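All runs are simulated for substances that don't exist, noise included.

At 30.0 h the gamma flask, charged with 14 mM of free catalyst, shows 0% of its starting material and 84% of target; that reading is our yardstick.

in all of them: starting material 0.10 M

| charge | reagent | free catalyst | remark | time |
|---|---|---|---|---|
| alpha | 0.40 M | 1.4 mM | run made earlier |  |
| gamma | 0.40 M | 14 mM | run made earlier |  |
| ochre | 0.400 M | 5.0 mM |  | 50 h |
| violet | 0.400 M | 6.0 mM |  | 50 h |
| red | 0.400 M | 3.3 mM |  | 50 h |
| teal | 0.400 M | 10 mM |  | 50 h |
| green | 0.400 M | 1.0 mM |  | 50 h |

| run | time / h | target / % | starting material / % |
|---|---|---|---|
| alpha | 8.00 | 1 | 98 |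
| alpha | 15.0 | 4 | 92 |
| alpha | 25.0 | 8 | 83 |
| alpha | 30.0 | 11 | 84 |
| alpha | 40.0 | 13 | 81 |
| alpha | 48.0 | 16 | 75 |
| gamma | 4.00 | 14 | 74 |
| gamma | 6.00 | 22 | 66 |
| gamma | 12.0 | 42 | 39 |
| gamma | 20.0 | 67 | 12 |
| gamma | 30.0 | 84 | 0 |
| gamma | 48.0 | 89 | 0 |

(each reading ± 1.5 percentage points)

- the numbers in the tables scatter by 1.5 percentage points (one standard deviation)

- the flasks put in order of amount of target, in percent of the starting material charged, best first, at 50 h (ochre / violet / red / teal / green)
- the amount of target, in percent of the starting material charged of the flask you put first, at 50 h
- the amount of target, in percent of the starting material charged of the flask you put last, at 50 h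

A catalyst is given back after each turn, so as a first estimate, to be held against the runs, we suppose that a flask with less catalyst follows gamma's curve on a slower clock, at equal charges of starting material and reagent; this supposition is good as far as the rate of every step goes with the catalyst charge. Gamma holds ten times the catalyst of alpha, so alpha's 48.0 h should count as 4.80 h on gamma's clock, and its 16% of target does lie between gamma's 14% at 4.00 h and 22% at 6.00 h. So, as an estimate, we read each flask on gamma's clock: its hours times its catalyst over gamma's catalyst.

The clock gives a crossing. Starting material is the limiting reagent, with 0.10 M against 0.400 M of reagent, and scaling gamma's 30.0 h to 50 h gives the catalyst charge that uses it up by then, the crossing charge 8.40 mM. On this estimate, a flask below this charge still stands on the rising part of gamma's curve at 50 h, and a flask above it stands on the stretch where gamma's target read from 84% to 89%. Teal, at 10 mM, is above the crossing, at 35.7 h on the clock, so we expect target near those two readings. The other flasks are below it, and since gamma's target rose at each reading, their order follows their catalyst. Green reaches 3.57 h on the clock, before gamma's earliest reading, so we expect less target than that reading's 14%.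

The forecast gives teal > violet > ochre > red > green, with 84% (77% to 89%) for teal and 12% (8% to 16%) for green: “There is no sign of target decaying, so more catalyst should simply give more target at 50 h.”

The flasks come out as teal > violet > ochre > red > green, with 83.9% of target in teal and 10.3% in green, under these equations:

    starting material + free catalyst ⇌ catalyst intermediate A (K = 27.0 /M, k = 37.0 /M/h)
    catalyst intermediate D → free catalyst + target (k = 0.630 /h)
    catalyst intermediate C ⇌ catalyst intermediate D (K = 2.60, k = 3.10 /h)
    catalyst intermediate A ⇌ catalyst intermediate B (K = 2.30, k = 90.0 /h)
    starting material + target → side product (k = 0.190 /M/h)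
    reagent + catalyst intermediate B → catalyst intermediate C (k = 9.40 /M/h)

Teal, past the crossing, ends with 99.9% conversion of its starting material. The clock stays an estimate, since the step from starting material and target to side product holds no catalyst: green left for 500 h reaches the same clock reading as teal at 50 h, yet holds 36.7% of target against teal's 83.9%. The crossing charge serves once more on green's recipe with 0.0040 M of free catalyst: that is below 8.40 mM and reaches 14.3 h on gamma's clock, between gamma's 42% at 12.0 h and 67% at 20.0 h, and that flask gives 44.6% of target with 29.0% of its starting material left.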